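A direct plan would brominate 1-(3,4,5-trimethoxyphenyl)ethan-1-one A1 twice on the ring to the 2,6-dibromo ketone A2, condense it with methyl 3,4-bis(benzyloxy)benzoate A3 to the 1,3-diketone A4, close ring C at O1–C8a by copper-mediated O-arylation while methoxide replaces the second bromide, giving the dibenzyl flavone A5, and end with hydrogenolysis. Its weakest steps would be:
- the double ring bromination, since α-bromination of the methyl ketone would compete and the second bromine would have to enter a crowded position;
- the Claisen condensation of the twisted, di-ortho-substituted ketone, which would be slow and reversible under methoxide;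
- the merged double C–O coupling at two hindered C–Br bonds, where hydrodebromination and retro-Claisen cleavage would compete.

The route would rest on closing ring C at the C4–C4a carbon–carbon bond instead of at O1. The feature exploited is that ring A, once all five of its oxygens are in place as 2,3,4,5-tetramethoxyphenol, has exactly one free carbon, the future C4a, activated by an ortho and a para methoxy group. The phenol oxygen (O1) would be joined to C2 by conjugate addition to an arylpropiolate, and the derived 3-aryl-3-(aryloxy)acrylic acid would be cycloacylated at that carbon, the acid medium also releasing the ring B catechol from its ketal. Ring halogenation, Claisen condensation and copper-mediated C–O coupling would have no counterpart, and no regiochemical choice would remain.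

Key step: step 6

Assumption: the target has no stereocentre, so only the alkene geometry of the acrylic acid intermediate needs comment (both isomers would converge in the key step), and 1,2,3,4-tetramethoxybenzene is taken as a catalogue compound.

Step 1
Reactants: 1 1,2,3,4-tetramethoxybenzene
Product: 4 2,3,4,5-tetramethoxyphenol, via aryllithium 2 (not isolated), via lithium aryltrimethoxyborate 3 (not isolated)
Conditions: n-BuLi (1.2 equiv), TMEDA, THF, 0 °C, 2 h; B(OMe)3, −78 °C → rt; AcOH, then 30% H2O2, 0 °C → rt; N2 throughout
Reagents that add atoms: hydrogen peroxide OO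
Why: Directed ortho-metalation at one of the two equivalent ring CH positions (each ortho to a methoxy group), borylation of the aryllithium and oxidation of the C–B bond by 1,2-migration of the aryl group from boron to peroxide oxygen should place the hydroxyl exactly where lithium stood; no stereocentre is formed.

Step 2
Reactants: 5 3,4-dihydroxybenzaldehyde
Product: 6 2,2-diphenyl-1,3-benzodioxole-5-carbaldehyde
Conditions: Ph2CCl2 (1.3 equiv), Ph2O, 175 °C, 30 min, N2 stream
Reagents that add atoms: dichlorodiphenylmethane ClC(Cl)(c1ccccc1)c1ccccc1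
Why: Ketalisation of the catechol with the geminal dichloride (two successive substitutions through the chlorodiphenylmethyl cation, HCl being driven off) should mask both phenols as a diphenylmethylene ketal that tolerates organolithium reagents and base but is cleaved by aqueous acid; no stereocentre is formed.

Step 3
Reactants: 6 2,2-diphenyl-1,3-benzodioxole-5-carbaldehyde
Product: 7 5-(2,2-dibromoethenyl)-2,2-diphenyl-1,3-benzodioxole
Conditions: CBr4 (1.5 equiv), PPh3 (3 equiv), CH2Cl2, 0 °C, 1 h
Reagents that add atoms: carbon tetrabromide BrC(Br)(Br)Br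
Why: First stage of the Corey–Fuchs sequence, a Wittig-type olefination of the aldehyde by the dibromomethylene ylide made in the flask from PPh3 and CBr4, should give the 1,1-dibromoalkene without touching the ketal; no stereocentre is formed.

Step 4
Reactants: 7 5-(2,2-dibromoethenyl)-2,2-diphenyl-1,3-benzodioxole
Product: 9 methyl 3-(2,2-diphenyl-1,3-benzodioxol-5-yl)prop-2-ynoate, via lithium acetylide 8 (not isolated)
Conditions: n-BuLi (2.1 equiv), THF, −78 °C, 1 h; ClCO2Me (1.5 equiv), −78 → 0 °C
Reagents that add atoms: methyl chloroformate COC(=O)Cl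
Why: Second stage of the Corey–Fuchs sequence, in which bromine–lithium exchange, loss of LiBr with 1,2-shift and deprotonation by the second equivalent of n-BuLi should give the lithium acetylide, followed by C-acylation with the chloroformate to the ynoate; no stereocentre is formed.

Step 5
Reactants: 4 2,3,4,5-tetramethoxyphenol; 9 methyl 3-(2,2-diphenyl-1,3-benzodioxol-5-yl)prop-2-ynoate
Product: 11 (2Z)-3-(2,2-diphenyl-1,3-benzodioxol-5-yl)-3-(2,3,4,5-tetramethoxyphenoxy)prop-2-enoic acid, via methyl ester 10 (not isolated)
Conditions: Cs2CO3 (0.3 equiv), MeCN, N2, 70 °C, 12 h; then LiOH·H2O (3 equiv), THF–MeOH–H2O, rt, 6 h; cold 1 M HCl to pH 3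
Reagents that add atoms: lithium hydroxide [Li+].[OH-]
Why: Base-catalysed oxa-Michael addition of the phenoxide to the ynoate should form O1–C2, anti addition placing the aryloxy group cis to the ester ((Z)-alkene, the geometry needed for ring closure, although the (E) isomer would also serve), and saponification at the acyl carbon should then free the acid; no stereocentre is formed.

Step 6
Reactants: 11 (2Z)-3-(2,2-diphenyl-1,3-benzodioxol-5-yl)-3-(2,3,4,5-tetramethoxyphenoxy)prop-2-enoic acid
Product: 13 2-(3,4-dihydroxyphenyl)-5,6,7,8-tetramethoxy-4H-chromen-4-one (3',4'-dihydroxy-5,6,7,8-tetramethoxyflavone), via ketal flavone 12 (not isolated)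
Conditions: Eaton's reagent (7.7 wt % P2O5 in MeSO3H), N2, 0 → 35 °C, 3 h; then ice–H2O/THF, 60 °C, 2 h
Reagents that add atoms: none
Why: P2O5 in MeSO3H should turn the acid into a mixed anhydride and then an acylium ion stabilised as a ketene–oxocarbenium form (O=C=CH–C(Ar)=O+–Ar), which attacks the one unsubstituted carbon of the pentaoxygenated ring (ortho to the ether oxygen and to one methoxy group, para to another) and rearomatises by loss of a proton, forming C4–C4a. The closest known reaction type is the Ruhemann flavone synthesis, the acid-mediated Friedel–Crafts cycloacylation of 3-aryloxycinnamic acids, also used for chromones from 3-aryloxyacrylic acids. Ring C is closed as a six-membered ring at a carbon–carbon bond by electrophilic aromatic substitution (formally 6-exo-dig at the acylium carbon), and no stereocentre is formed. The alkene geometry is not decisive, since reversible protonation at C2 and the single-bond character of C2–C3 in the ketene form let the (E) acid drain through the (Z) acid. The step needs acylation of ring A in preference to five-membered closure onto ring B (an indenone) and to demethylation, which the far greater nucleophilicity of ring A, the six-membered transition state and the mild temperature with a non-nucleophilic counter-ion should secure. The ketal is ionised in the acid to an aryloxy(diphenyl)carbenium ion, which also deactivates ring B, and is hydrolysed on the warm aqueous quench to the catechol and benzophenone, so that 12 is not isolated.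

**Compound list**
1 | 1,2,3,4-tetramethoxybenzene | COc1ccc(OC)c(OC)c1OC | starting material
2 | (2,3,4,5-tetramethoxyphenyl)lithium | [Li]c1cc(OC)c(OC)c(OC)c1OC | intermediate
3 | lithium trimethoxy(2,3,4,5-tetramethoxyphenyl)borate | [Li+].CO[B-](OC)(OC)c1cc(OC)c(OC)c(OC)c1OC | intermediate
4 | 2,3,4,5-tetramethoxyphenol | COc1cc(O)c(OC)c(OC)c1OC | intermediate
5 | 3,4-dihydroxybenzaldehyde | O=Cc1ccc(O)c(O)c1 | starting material
6 | 2,2-diphenyl-1,3-benzodioxole-5-carbaldehyde | O=Cc1ccc2OC(c3ccccc3)(c3ccccc3)Oc2c1 | intermediate
7 | 5-(2,2-dibromoethenyl)-2,2-diphenyl-1,3-benzodioxole | BrC(Br)=Cc1ccc2OC(c3ccccc3)(c3ccccc3)Oc2c1 | intermediate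
8 | lithium (2,2-diphenyl-1,3-benzodioxol-5-yl)acetylide | [Li]C#Cc1ccc2OC(c3ccccc3)(c3ccccc3)Oc2c1 | intermediate
9 | methyl 3-(2,2-diphenyl-1,3-benzodioxol-5-yl)prop-2-ynoate | COC(=O)C#Cc1ccc2OC(c3ccccc3)(c3ccccc3)Oc2c1 | intermediate
10 | methyl (2Z)-3-(2,2-diphenyl-1,3-benzodioxol-5-yl)-3-(2,3,4,5-tetramethoxyphenoxy)prop-2-enoate | COC(=O)/C=C(\Oc1cc(OC)c(OC)c(OC)c1OC)c1ccc2OC(c3ccccc3)(c3ccccc3)Oc2c1 | intermediate
11 | (2Z)-3-(2,2-diphenyl-1,3-benzodioxol-5-yl)-3-(2,3,4,5-tetramethoxyphenoxy)prop-2-enoic acid | OC(=O)/C=C(\Oc1cc(OC)c(OC)c(OC)c1OC)c1ccc2OC(c3ccccc3)(c3ccccc3)Oc2c1 | intermediate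
12 | 2-(2,2-diphenyl-1,3-benzodioxol-5-yl)-5,6,7,8-tetramethoxy-4H-chromen-4-one | COc1c(OC)c(OC)c2c(=O)cc(-c3ccc4OC(c5ccccc5)(c5ccccc5)Oc4c3)oc2c1OC | intermediate
13 | 2-(3,4-dihydroxyphenyl)-5,6,7,8-tetramethoxy-4H-chromen-4-one | COc1c(OC)c(OC)c2c(=O)cc(-c3ccc(O)c(O)c3)oc2c1OC | target

Total step count: 6. Longest linear sequence: 5 steps (steps 2, 3, 4, 5 and 6, from 3,4-dihydroxybenzaldehyde).

Steps most likely to fail:

Step 6. The acid might lose CO2 by protonation at C2 before it is activated, the acylium ion might close onto ring B, the ketal-derived cation might alkylate an electron-rich ring, or the peri methoxy group might be lost in the acid. In that case C4 would be brought in as carbon monoxide and ring C closed without strong acid. The fallback would set out from phenol 4 and dibromoalkene 7. Phenol 4 would be iodinated at its only free position (NIS, MeCN, 0 °C) to 2-iodo-3,4,5,6-tetramethoxyphenol F1. Dibromoalkene 7 would be converted (n-BuLi, THF, −78 °C, then aq NH4Cl) into 5-ethynyl-2,2-diphenyl-1,3-benzodioxole F2. The two would be joined under CO (balloon) with PdCl2(PPh3)2 in Et2NH at 60–80 °C by carbonylative Sonogashira coupling and 6-endo oxa-Michael closure. This would come back to the route at ketal flavone 12, which AcOH–H2O (4:1, reflux) would hydrolyse to 13.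

Step 5. The conjugate addition might be too slow on the electron-rich ynoate while the phenoxide is oxidised, or hydroxide might displace the aryloxide by addition–elimination during saponification. In that case the acceptor would be changed to an ynal and the acid made by oxidation instead of hydrolysis. The fallback would set out from dibromoalkene 7 and phenol 4. Dibromoalkene 7 (n-BuLi, THF, −78 °C, then DMF) would give 3-(2,2-diphenyl-1,3-benzodioxol-5-yl)prop-2-ynal F3. Phenol 4 would add to it at room temperature (K2CO3 cat., MeCN, N2) to give (2Z)-3-(2,2-diphenyl-1,3-benzodioxol-5-yl)-3-(2,3,4,5-tetramethoxyphenoxy)prop-2-enal F4. Pinnick oxidation (NaClO2, NaH2PO4, 2-methyl-2-butene in large excess, t-BuOH–H2O) would return to the route at acid 11.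

Step 1. The peroxide might over-oxidise the very electron-rich phenol to a quinone, or lithiation might stay incomplete. In that case the oxygen would be introduced through a formyl group. The fallback would set out from 1. Vilsmeier–Haack formylation of 1 (POCl3, DMF, 80 °C) would give 2,3,4,5-tetramethoxybenzaldehyde F5. Baeyer–Villiger oxidation (mCPBA, CH2Cl2, 0 °C → rt) would give 2,3,4,5-tetramethoxyphenyl formate F6, in which the new oxygen is masked against further oxidation. Methanolysis (K2CO3, MeOH, N2) would return to the route at phenol 4.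

Further compounds
F1 | step 6 | 2-iodo-3,4,5,6-tetramethoxyphenol | COc1c(I)c(O)c(OC)c(OC)c1OC
F2 | step 6 | 5-ethynyl-2,2-diphenyl-1,3-benzodioxole | C#Cc1ccc2OC(c3ccccc3)(c3ccccc3)Oc2c1
F3 | step 5 | 3-(2,2-diphenyl-1,3-benzodioxol-5-yl)prop-2-ynal | O=CC#Cc1ccc2OC(c3ccccc3)(c3ccccc3)Oc2c1
F4 | step 5 | (2Z)-3-(2,2-diphenyl-1,3-benzodioxol-5-yl)-3-(2,3,4,5-tetramethoxyphenoxy)prop-2-enal | O=C/C=C(\Oc1cc(OC)c(OC)c(OC)c1OC)c1ccc2OC(c3ccccc3)(c3ccccc3)Oc2c1
F5 | step 1 | 2,3,4,5-tetramethoxybenzaldehyde | O=Cc1cc(OC)c(OC)c(OC)c1OC
F6 | step 1 | 2,3,4,5-tetramethoxyphenyl formate | O=COc1cc(OC)c(OC)c(OC)c1OC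
A1 | direct plan | 1-(3,4,5-trimethoxyphenyl)ethan-1-one | CC(=O)c1cc(OC)c(OC)c(OC)c1
A2 | direct plan | 1-(2,6-dibromo-3,4,5-trimethoxyphenyl)ethan-1-one | CC(=O)c1c(Br)c(OC)c(OC)c(OC)c1Br
A3 | direct plan | methyl 3,4-bis(benzyloxy)benzoate | COC(=O)c1ccc(OCc2ccccc2)c(OCc2ccccc2)c1
A4 | direct plan | 1-[3,4-bis(benzyloxy)phenyl]-3-(2,6-dibromo-3,4,5-trimethoxyphenyl)propane-1,3-dione | O=C(CC(=O)c1ccc(OCc2ccccc2)c(OCc2ccccc2)c1)c1c(Br)c(OC)c(OC)c(OC)c1Br
A5 | direct plan | 2-[3,4-bis(benzyloxy)phenyl]-5,6,7,8-tetramethoxy-4H-chromen-4-one | COc1c(OC)c(OC)c2c(=O)cc(-c3ccc(OCc4ccccc4)c(OCc4ccccc4)c3)oc2c1OC
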